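**Strategy.** Both 2,3-dihydrobenzofurans are treated as ring-contracted flavanones. In the key step PhI(OAc)2 in trimethyl orthoformate makes ring-A carbon C4a of (2R)-5-methoxy-2-(4-methoxyphenyl)chroman-4-one migrate from the carbonyl carbon to C3. The pyranone contracts to the dihydrofuran, forming the C3–C3a bond of the styryl-bearing benzofuran, and the carbonyl carbon is pushed out as a CO2Me handle. This exploits benzofuran C3a lying between oxygen-bearing C7a and C4, the pattern of C4a in a 5-oxygenated flavanone, so regiochemistry is automatic. The handle is exchanged for the second benzofuran (made the same way) by decarboxylative arylation; C–H borylation/Suzuki styrylation and demethylation finish.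

Key step: step 3

Assumption: (S)-t-BuPyOx is taken to deliver the (2R)-flavanone and (R)-t-BuPyOx the (2S)-flavanone, by analogy with the enone face this ligand selects in additions to cyclic enones; should the sense be the reverse, the two ligand antipodes are exchanged between steps 2 and 5. Compounds 1, 4, 10, 16 and 21 are taken as purchased.

**Step 1**
Reactants: 1 1-(2-hydroxy-6-methoxyphenyl)ethan-1-one
Product: 3 5-methoxy-4H-chromen-4-one, via enaminone 2 (not isolated)
Conditions: Me2NCH(OMe)2, 100 °C; then 2 M HCl, CH2Cl2, 40 °C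
Reagents that add atoms: N,N-dimethylformamide dimethyl acetal, COC(OC)N(C)C
Why: Condensation of the methyl ketone with the amide acetal gives the enaminone, whose phenol adds to the β-carbon and expels dimethylamine under acid (enaminone route to chromones); no stereocentre is formed.

**Step 2**
Reactants: 3 5-methoxy-4H-chromen-4-one; 4 (4-methoxyphenyl)boronic acid
Product: 5 (2R)-5-methoxy-2-(4-methoxyphenyl)chroman-4-one
Conditions: Pd(OCOCF3)2 (5 mol%), (S)-t-BuPyOx (6 mol%), NH4PF6, H2O, ClCH2CH2Cl, 60 °C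
Reagents that add atoms: none
Why: Asymmetric conjugate addition of an arylboronic acid to a chromone under cationic divalent palladium catalysis; the aryl group is delivered to C2 on the enone face left open by the tert-butyl group of the ligand, which sets C2 as R.

**Step 3**
Reactants: 5 (2R)-5-methoxy-2-(4-methoxyphenyl)chroman-4-one
Product: 8 methyl (2R,3R)-4-methoxy-2-(4-methoxyphenyl)-2,3-dihydro-1-benzofuran-3-carboxylate, via enol ether 6 (not isolated), via iodane 7 (not isolated)
Conditions: PhI(OAc)2 (1.2 equiv), H2SO4 (0.5 equiv), HC(OMe)3, 25 °C; aqueous NaHCO3 work-up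
Reagents that add atoms: trimethyl orthoformate, COC(OC)OC; water, O
Why: Acid and HC(OMe)3 turn ketone 5 into enol ether 6, which attacks trivalent iodine through C3 on the face anti to the C2 aryl group and takes up methanol at C4 to give iodane 7; loss of PhI then drives the 1,2-shift of ring-A carbon C4a from C4 to C3, and the dimethoxycarbenium ion left at the old C4 ends as the methyl ester on work-up. The closest known reaction is the hypervalent-iodine (or trivalent-thallium) oxidative ring contraction of flavanones to methyl 2-aryl-2,3-dihydrobenzofuran-3-carboxylates, a semipinacol-type 1,2-aryl migration. The dihydrofuran is closed by contraction of the six-membered pyranone: the new C3–C3a bond forms by migration of the aryl carbon antiperiplanar to the equatorial C–I bond, with inversion at C3. C2 is not touched and stays R; the new C3 centre is set trans to the C2 aryl group by the anti iodination/invertive shift, is also the thermodynamic arrangement of this epimerisable ester, and is replaced again in step 10. The step needs migration of ring A in preference to migration of the C2 aryl group (isoflavone path) or dehydrogenation to the flavone; this is secured by the ketal oxygens at C4, which stabilise the cation left behind, and by the two ortho oxygen substituents (O1 and 5-OMe) that raise the migratory aptitude of C4a, while the position on ring A is fixed because only C4a can migrate.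

**Step 4**
Reactants: 8 methyl (2R,3R)-4-methoxy-2-(4-methoxyphenyl)-2,3-dihydro-1-benzofuran-3-carboxylate
Product: 9 (2R,3R)-4-methoxy-2-(4-methoxyphenyl)-2,3-dihydro-1-benzofuran-3-carboxylic acid
Conditions: LiOH·H2O, THF/MeOH/H2O, 25 °C; then 1 M HCl
Reagents that add atoms: lithium hydroxide, [Li+].[OH-]
Why: Saponification of the methyl ester; C2 is not acidic and is untouched, and any epimerisation at C3 only returns the trans acid, whose C3 configuration is immaterial for step 10.

**Step 5**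
Reactants: 3 5-methoxy-4H-chromen-4-one; 10 (3,4-dimethoxyphenyl)boronic acid
Product: 11 (2S)-2-(3,4-dimethoxyphenyl)-5-methoxychroman-4-one
Conditions: Pd(OCOCF3)2 (5 mol%), (R)-t-BuPyOx (6 mol%), NH4PF6, H2O, ClCH2CH2Cl, 60 °C
Reagents that add atoms: none
Why: The same asymmetric conjugate addition as in step 2, now with the antipodal ligand, so that the aryl group enters the opposite enone face and C2 is set as S.

**Step 6**
Reactants: 11 (2S)-2-(3,4-dimethoxyphenyl)-5-methoxychroman-4-one
Product: 14 methyl (2S,3S)-2-(3,4-dimethoxyphenyl)-4-methoxy-2,3-dihydro-1-benzofuran-3-carboxylate, via enol ether 12 (not isolated), via iodane 13 (not isolated)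
Conditions: PhI(OAc)2 (1.2 equiv), H2SO4 (0.5 equiv), HC(OMe)3, 25 °C; aqueous NaHCO3 work-up
Reagents that add atoms: trimethyl orthoformate, COC(OC)OC; water, O
Why: The same oxidative ring contraction of a flavanone as in step 3 (1,2-shift of ring-A carbon C4a from C4 to C3 through enol ether 12 and iodane 13); C2 stays S and the ester at C3 is set trans to the C2 aryl group.

**Step 7**
Reactants: 14 methyl (2S,3S)-2-(3,4-dimethoxyphenyl)-4-methoxy-2,3-dihydro-1-benzofuran-3-carboxylate
Product: 15 (2S,3S)-2-(3,4-dimethoxyphenyl)-4-methoxy-2,3-dihydro-1-benzofuran-3-carboxylic acid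
Conditions: LiOH·H2O, THF/MeOH/H2O, 25 °C; then 1 M HCl
Reagents that add atoms: lithium hydroxide, [Li+].[OH-]
Why: Saponification as in step 4; C2 is untouched.

**Step 8**
Reactants: 15 (2S,3S)-2-(3,4-dimethoxyphenyl)-4-methoxy-2,3-dihydro-1-benzofuran-3-carboxylic acid; 16 1-bromo-3,5-dimethoxybenzene
Product: 17 (2S,3S)-2-(3,4-dimethoxyphenyl)-3-(3,5-dimethoxyphenyl)-4-methoxy-2,3-dihydro-1-benzofuran
Conditions: Ir[dF(CF3)ppy]2(dtbbpy)PF6 (2 mol%), NiCl2(dme) (10 mol%), dtbbpy (15 mol%), Cs2CO3, DMF, blue LEDs, 25 °C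
Reagents that add atoms: none
Why: Metallaphotoredox decarboxylative arylation: the carboxylate is oxidised by excited Ir[dF(CF3)ppy]2(dtbbpy)PF6, CO2 is lost, and the benzylic C3 radical is taken up by the aryl–nickel species formed from 16 and coupled by reductive elimination; the aryl group enters anti to the C2 aryl group, which sets C3 as S (trans).

**Step 9**
Reactants: 17 (2S,3S)-2-(3,4-dimethoxyphenyl)-3-(3,5-dimethoxyphenyl)-4-methoxy-2,3-dihydro-1-benzofuran
Product: 19 (2S,3S)-6-bromo-2-(3,4-dimethoxyphenyl)-3-(3,5-dimethoxyphenyl)-4-methoxy-2,3-dihydro-1-benzofuran, via aryl boronate 18 (not isolated)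
Conditions: [Ir(OMe)(cod)]2 (1.5 mol%), dtbpy (3 mol%), B2pin2, THF, 80 °C; then CuBr2 (3 equiv), MeOH/H2O, 80 °C
Reagents that add atoms: bis(pinacolato)diboron, CC1(C)OB(OC1(C)C)B1OC(C)(C)C(C)(C)O1 (boryl group of 18 only); copper dibromide, [Cu+2].[Br-].[Br-]
Why: Sterically governed C–H borylation catalysed by [Ir(OMe)(cod)]2/dtbpy takes place at C6 of the benzofuran ring, the only C–H bond with no ortho substituent, and CuBr2 then replaces boron by bromine (copper-mediated bromodeboronation); no stereocentre is touched.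

**Step 10**
Reactants: 9 (2R,3R)-4-methoxy-2-(4-methoxyphenyl)-2,3-dihydro-1-benzofuran-3-carboxylic acid; 19 (2S,3S)-6-bromo-2-(3,4-dimethoxyphenyl)-3-(3,5-dimethoxyphenyl)-4-methoxy-2,3-dihydro-1-benzofuran
Product: 20 (2R,3R)-3-[(2S,3S)-2-(3,4-dimethoxyphenyl)-3-(3,5-dimethoxyphenyl)-4-methoxy-2,3-dihydro-1-benzofuran-6-yl]-4-methoxy-2-(4-methoxyphenyl)-2,3-dihydro-1-benzofuran
Conditions: 9 (1.5 equiv), Ir[dF(CF3)ppy]2(dtbbpy)PF6 (2 mol%), NiCl2(dme) (10 mol%), dtbbpy (15 mol%), Cs2CO3, DMF, blue LEDs, 25 °C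
Reagents that add atoms: none
Why: The same metallaphotoredox decarboxylative arylation as in step 8 joins the two halves; the planar benzylic C3 radical from 9 is arylated on the face anti to the C2 aryl group, which sets C3 as R (trans), while the three existing stereocentres are not involved.

**Step 11**
Reactants: 20 (the heptamethyl ether from step 10); 21 1-[(E)-2-bromoethenyl]-4-methoxybenzene
Product: 23 (2R,3R)-3-[(2S,3S)-2-(3,4-dimethoxyphenyl)-3-(3,5-dimethoxyphenyl)-4-methoxy-2,3-dihydro-1-benzofuran-6-yl]-4-methoxy-2-(4-methoxyphenyl)-6-[(E)-2-(4-methoxyphenyl)ethenyl]-2,3-dihydro-1-benzofuran, via aryl boronate 22 (not isolated)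
Conditions: [Ir(OMe)(cod)]2 (2.5 mol%), dtbpy (5 mol%), B2pin2, THF, 80 °C; then Pd(dppf)Cl2 (5 mol%), 21 (1.5 equiv), aqueous K3PO4, 70 °C
Reagents that add atoms: bis(pinacolato)diboron, CC1(C)OB(OC1(C)C)B1OC(C)(C)C(C)(C)O1 (boryl group of 22 only)
Why: One-pot C–H borylation/Suzuki–Miyaura coupling: in 20 the only C–H bond without an ortho substituent is C6 of the upper benzofuran, so the boronate forms there and couples with the alkenyl bromide with retention of the E geometry.

**Step 12**
Reactants: 23 (the octamethyl ether from step 11)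
Product: 24 (2R,3R)-3-[(2S,3S)-2-(3,4-dihydroxyphenyl)-3-(3,5-dihydroxyphenyl)-4-hydroxy-2,3-dihydro-1-benzofuran-6-yl]-2-(4-hydroxyphenyl)-6-[(E)-2-(4-hydroxyphenyl)ethenyl]-2,3-dihydro-1-benzofuran-4-ol
Conditions: BCl3 (20 equiv), n-Bu4NI (20 equiv), CH2Cl2, 0 °C to 25 °C; then ice-water
Reagents that add atoms: none
Why: Lewis acid/iodide cleavage of aryl methyl ethers (boron coordinates the ether oxygen and iodide removes the methyl group by SN2); the conditions are mild enough that the stilbene and the trans-dihydrofurans should persist, and no stereocentre is touched.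

**Compound list**
1 | 1-(2-hydroxy-6-methoxyphenyl)ethan-1-one | CC(=O)c1c(O)cccc1OC | starting material
2 | (E)-3-(dimethylamino)-1-(2-hydroxy-6-methoxyphenyl)prop-2-en-1-one (not isolated) | CN(C)/C=C/C(=O)c1c(O)cccc1OC | intermediate
3 | 5-methoxy-4H-chromen-4-one | O=c1ccoc2cccc(OC)c12 | intermediate
4 | (4-methoxyphenyl)boronic acid | COc1ccc(B(O)O)cc1 | starting material
5 | (2R)-5-methoxy-2-(4-methoxyphenyl)chroman-4-one | O=C1C[C@H](c2ccc(OC)cc2)Oc2cccc(OC)c21 | intermediate
6 | (2R)-4,5-dimethoxy-2-(4-methoxyphenyl)-2H-chromene (not isolated) | COC1=C[C@H](c2ccc(OC)cc2)Oc2cccc(OC)c21 | intermediate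
7 | (2S,3S)-3-[acetoxy(phenyl)-λ3-iodanyl]-4,4,5-trimethoxy-2-(4-methoxyphenyl)chromane, iodine trans to the C2 aryl group (not isolated) | COC1(OC)[C@@H](I(OC(C)=O)c2ccccc2)[C@H](c2ccc(OC)cc2)Oc2cccc(OC)c21 | intermediate
8 | methyl (2R,3R)-4-methoxy-2-(4-methoxyphenyl)-2,3-dihydro-1-benzofuran-3-carboxylate (trans) | COC(=O)[C@H]1[C@H](c2ccc(OC)cc2)Oc2cccc(OC)c21 | intermediate
9 | (2R,3R)-4-methoxy-2-(4-methoxyphenyl)-2,3-dihydro-1-benzofuran-3-carboxylic acid (trans) | OC(=O)[C@H]1[C@H](c2ccc(OC)cc2)Oc2cccc(OC)c21 | intermediate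
10 | (3,4-dimethoxyphenyl)boronic acid | COc1ccc(B(O)O)cc1OC | starting material
11 | (2S)-2-(3,4-dimethoxyphenyl)-5-methoxychroman-4-one | O=C1C[C@@H](c2ccc(OC)c(OC)c2)Oc2cccc(OC)c21 | intermediate
12 | (2S)-2-(3,4-dimethoxyphenyl)-4,5-dimethoxy-2H-chromene (not isolated) | COC1=C[C@@H](c2ccc(OC)c(OC)c2)Oc2cccc(OC)c21 | intermediate
13 | (2R,3R)-3-[acetoxy(phenyl)-λ3-iodanyl]-2-(3,4-dimethoxyphenyl)-4,4,5-trimethoxychromane, iodine trans to the C2 aryl group (not isolated) | COC1(OC)[C@H](I(OC(C)=O)c2ccccc2)[C@@H](c2ccc(OC)c(OC)c2)Oc2cccc(OC)c21 | intermediate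
14 | methyl (2S,3S)-2-(3,4-dimethoxyphenyl)-4-methoxy-2,3-dihydro-1-benzofuran-3-carboxylate (trans) | COC(=O)[C@@H]1[C@@H](c2ccc(OC)c(OC)c2)Oc2cccc(OC)c21 | intermediate
15 | (2S,3S)-2-(3,4-dimethoxyphenyl)-4-methoxy-2,3-dihydro-1-benzofuran-3-carboxylic acid (trans) | OC(=O)[C@@H]1[C@@H](c2ccc(OC)c(OC)c2)Oc2cccc(OC)c21 | intermediate
16 | 1-bromo-3,5-dimethoxybenzene | COc1cc(Br)cc(OC)c1 | starting material
17 | (2S,3S)-2-(3,4-dimethoxyphenyl)-3-(3,5-dimethoxyphenyl)-4-methoxy-2,3-dihydro-1-benzofuran (trans) | c1cc(OC)c2c(c1)O[C@H](c1ccc(OC)c(OC)c1)[C@H]2c1cc(OC)cc(OC)c1 | intermediate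
18 | 6-(4,4,5,5-tetramethyl-1,3,2-dioxaborolan-2-yl) derivative of 17 (not isolated) | CC1(C)OB(OC1(C)C)c1cc(OC)c2c(c1)O[C@H](c1ccc(OC)c(OC)c1)[C@H]2c1cc(OC)cc(OC)c1 | intermediate
19 | (2S,3S)-6-bromo-2-(3,4-dimethoxyphenyl)-3-(3,5-dimethoxyphenyl)-4-methoxy-2,3-dihydro-1-benzofuran | Brc1cc(OC)c2c(c1)O[C@H](c1ccc(OC)c(OC)c1)[C@H]2c1cc(OC)cc(OC)c1 | intermediate
20 | (2R,3R)-3-[(2S,3S)-2-(3,4-dimethoxyphenyl)-3-(3,5-dimethoxyphenyl)-4-methoxy-2,3-dihydro-1-benzofuran-6-yl]-4-methoxy-2-(4-methoxyphenyl)-2,3-dihydro-1-benzofuran | c1cc(OC)c2c(c1)O[C@@H](c1ccc(OC)cc1)[C@@H]2c1cc(OC)c2c(c1)O[C@H](c1ccc(OC)c(OC)c1)[C@H]2c1cc(OC)cc(OC)c1 | intermediate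
21 | 1-[(E)-2-bromoethenyl]-4-methoxybenzene | COc1ccc(/C=C/Br)cc1 | starting material
22 | 6-(4,4,5,5-tetramethyl-1,3,2-dioxaborolan-2-yl) derivative of 20, boron on the benzofuran that carries the 4-methoxyphenyl group (not isolated) | CC1(C)OB(OC1(C)C)c1cc(OC)c2c(c1)O[C@@H](c1ccc(OC)cc1)[C@@H]2c1cc(OC)c2c(c1)O[C@H](c1ccc(OC)c(OC)c1)[C@H]2c1cc(OC)cc(OC)c1 | intermediate
23 | octamethyl ether of the target: (2R,3R)-3-[(2S,3S)-2-(3,4-dimethoxyphenyl)-3-(3,5-dimethoxyphenyl)-4-methoxy-2,3-dihydro-1-benzofuran-6-yl]-4-methoxy-2-(4-methoxyphenyl)-6-[(E)-2-(4-methoxyphenyl)ethenyl]-2,3-dihydro-1-benzofuran | COc1ccc(/C=C/c2cc(OC)c3c(c2)O[C@@H](c2ccc(OC)cc2)[C@@H]3c2cc(OC)c3c(c2)O[C@H](c2ccc(OC)c(OC)c2)[C@H]3c2cc(OC)cc(OC)c2)cc1 | intermediate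
24 | (2R,3R)-3-[(2S,3S)-2-(3,4-dihydroxyphenyl)-3-(3,5-dihydroxyphenyl)-4-hydroxy-2,3-dihydro-1-benzofuran-6-yl]-2-(4-hydroxyphenyl)-6-[(E)-2-(4-hydroxyphenyl)ethenyl]-2,3-dihydro-1-benzofuran-4-ol | Oc1ccc(/C=C/c2cc(O)c3c(c2)O[C@@H](c2ccc(O)cc2)[C@@H]3c2cc(O)c3c(c2)O[C@H](c2ccc(O)c(O)c2)[C@H]3c2cc(O)cc(O)c2)cc1 | target

**Count**
Total steps: 12. Longest linear sequence: 9 steps (steps 1, 5, 6, 7, 8, 9, 10, 11, 12).

**Steps most likely to fail**

Step 3 (key ring contraction). What may go wrong:
- migration of the C2 aryl group instead of ring A (isoflavone path);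
- dehydrogenation to the flavone;
- oxidation of the anisyl ring by PhI(OAc)2;
- acid-induced reversible opening of the C2–O1 bond, eroding the enantiomeric purity.

Fallback, from 5 back to 8: the same bond is made by a Wolff ring contraction. Flavanone 5 is trifluoroacetylated at C3 (LiHMDS, THF, −78 °C, CF3CO2CH2CF3) to the (2R)-3-trifluoroacetyl ketone F1. Detrifluoroacetylative diazo transfer (MsN3, Et3N, H2O, MeCN) gives (2S)-3-diazo-5-methoxy-2-(4-methoxyphenyl)chroman-4-one F2, spatially unchanged at C2. Irradiation at 365 nm in methanol expels nitrogen, ring-A carbon C4a shifts to the carbene carbon, and methanol traps the ketene. Equilibration with NaOMe/MeOH gives trans ester 8, where the route is rejoined.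

Step 10 (fragment union). What may go wrong:
- slow uptake of the hindered C3 radical by nickel, so that protodecarboxylation, radical dimerisation or hydrodebromination of 19 take over;
- incomplete facial selectivity at C3.

Fallback, from 9 and 19 back to 20: a thermal decarboxylative Negishi coupling. Acid 9 is converted with N-hydroxyphthalimide, N,N'-diisopropylcarbodiimide and DMAP in CH2Cl2 into the redox-active ester F3. Bromide 19 is converted by n-BuLi (THF, −78 °C) and then ZnCl2 into the arylzinc chloride F4. The two are coupled with NiCl2(dme)/dtbbpy in THF/DMF at 25 °C, again through the C3 radical and anti arylation, to give 20.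

Step 12 (global demethylation). What may go wrong:
- incomplete cleavage of eight ethers;
- acid-mediated oligomerisation of the electron-rich stilbene;
- ionisation of the benzylic C2–O bonds, with epimerisation or ring opening.

Fallback, from 20 back to 24: the ethers are cleaved before the alkene is present. Compound 20 is borylated as in step 11 (boronate 22) and treated with CuBr2 in MeOH/H2O to give the 6-bromo heptamethyl ether F5. BBr3 in CH2Cl2 (−78 °C to 25 °C) gives the heptaphenol bromide F6. A Heck reaction with 4-acetoxystyrene (Pd(OAc)2, P(o-tol)3, NaOAc, DMF, 100 °C) installs the E-styryl unit as the monoacetate F7. K2CO3 in MeOH removes the acetate to give target 24.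

**Further compounds**
F1 | step 3 | (2R)-5-methoxy-2-(4-methoxyphenyl)-3-(trifluoroacetyl)chroman-4-one (C3 undefined, largely enolised) | O=C(C1C(=O)c2c(OC)cccc2O[C@H]1c1ccc(OC)cc1)C(F)(F)F
F2 | step 3 | (2S)-3-diazo-5-methoxy-2-(4-methoxyphenyl)chroman-4-one | [N-]=[N+]=C1C(=O)c2c(OC)cccc2O[C@H]1c1ccc(OC)cc1
F3 | step 10 | 1,3-dioxoisoindolin-2-yl (2R,3R)-4-methoxy-2-(4-methoxyphenyl)-2,3-dihydro-1-benzofuran-3-carboxylate | O=C(ON1C(=O)c2ccccc2C1=O)[C@H]1[C@H](c2ccc(OC)cc2)Oc2cccc(OC)c21
F4 | step 10 | [(2S,3S)-2-(3,4-dimethoxyphenyl)-3-(3,5-dimethoxyphenyl)-4-methoxy-2,3-dihydro-1-benzofuran-6-yl]zinc chloride | Cl[Zn]c1cc(OC)c2c(c1)O[C@H](c1ccc(OC)c(OC)c1)[C@H]2c1cc(OC)cc(OC)c1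
F5 | step 12 | 6-bromo derivative of 20 (bromine on the benzofuran that carries the 4-methoxyphenyl group) | Brc1cc(OC)c2c(c1)O[C@@H](c1ccc(OC)cc1)[C@@H]2c1cc(OC)c2c(c1)O[C@H](c1ccc(OC)c(OC)c1)[C@H]2c1cc(OC)cc(OC)c1
F6 | step 12 | heptaphenol corresponding to F5 (all seven methyl ethers cleaved) | Brc1cc(O)c2c(c1)O[C@@H](c1ccc(O)cc1)[C@@H]2c1cc(O)c2c(c1)O[C@H](c1ccc(O)c(O)c1)[C@H]2c1cc(O)cc(O)c1
F7 | step 12 | target carrying an acetate on the styryl phenol | CC(=O)Oc1ccc(/C=C/c2cc(O)c3c(c2)O[C@@H](c2ccc(O)cc2)[C@@H]3c2cc(O)c3c(c2)O[C@H](c2ccc(O)c(O)c2)[C@H]3c2cc(O)cc(O)c2)cc1
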